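The earlier runs and the new flask come from a simulation for substances that don't exist; noise was put on by code.

Compare the partner charged with the product it has bought by the end of a run. A single-handed partner turns a racemic pair of substrates into two products; the new flask runs for 4.0 h.

| flask | left-handed substrate | right-handed substrate | partner | remark | time |
|---|---|---|---|---|---|
| south | 0.50 M | 0.50 M | 0.55 M | run made earlier |  |
| north-west | 0.50 M | 0.50 M | 0.83 M | run made earlier |  |
| flask | 0.50 M | 0.50 M | 1.10 M |  | 4.0 h |

- south (time / h: left-handed product / %, right-handed product / %, left-handed substrate / %): 0.667: 18, 3, 31; 1.33: 22, 10, 27; 2.00: 22, 9, 23; 2.50: 27, 10, 23
- north-west (time / h: left-handed product / %, right-handed product / %, left-handed substrate / %): 0.333: 14, 6, 31; 0.833: 24, 8, 26; 1.50: 28, 16, 24; 2.50: 33, 13, 16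

(standard deviation of a reading: 2 percentage points)

- left-handed product and right-handed product together, in percent of the left-handed substrate and right-handed substrate charged together, at 4.0 h
- excess of left-handed product over right-handed product in the product at 4.0 h
- whether the exchange between left-handed substrate and right-handed substrate keeps pace with the reaction: how far the product's excess at 4.0 h gets from its value without exchange to its value with instant exchange (above 80% keeps pace, below 20% hardly takes part, else lags behind)

- partner is single-handed; left-handed substrate and right-handed substrate are mirror images of each other, charged as a racemate, each of them at the stated concentration
- the analysis behind the earlier runs scatters by 2 percentage points, standard deviation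
- an excess is the difference of the two amounts in percent of their sum
- an excess is below zero if the other one leads
- the handed part of partner does not stay in what it makes, so the products of the two hands are mirror images too

The north-west run gives Y = 0.554, where the partner yield Y is the product of both hands made per partner charged. Its product sum rose by 2 percentage points over the last interval, a difference of readings too scattered to show a plateau, so carry Y as the reading at 2.50 h, not as a final value. Now apply it to the flask: its 1.10 M of partner exceeds the 1.00 M of substrates, but Y times that charge is 0.610 M, less than the substrates. Partner therefore stays the limiting reagent, and my own reckoning commits to y near 61.0%.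

The forecast differs: y 71% (65% to 77%), eP 29% (23% to 37%), exchange hardly takes part, reckoned with “partner = 0.10 + remaining substrates”.

The flask gives y 60.3% and eP 37.0%, and its exchange lags behind, getting 31% of the way to the excess with instant exchange.

    partner ⇌ dormant form (K = 0.550, k = 0.00490 /min)
    partner → decomposed reagent (k = 3.50 × 10⁻⁴ /min)
    achiral form → waste (k = 0.00110 /min)
    right-handed substrate ⇌ achiral form (K = 0.300, k = 0.00850 /min)
    partner + right-handed substrate → right-handed product (k = 0.0130 /M/min)
    2 partner → self-condensation product (k = 0.0110 /M/min)
    partner + left-handed substrate → left-handed product (k = 0.0390 /M/min)
    left-handed substrate ⇌ achiral form (K = 0.300, k = 0.00850 /min)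

In the flask at 4.00 h, partner stands at 4.41% of its charge, and 0.380 M of partner, a third of that charge, has gone into self-condensation product, two partner to each. Now charge 1.9 M of partner: Y gives 1.05 M, above the substrates, so the reckoning expects complete conversion. That neighbour flask gives y 75.0% and eP 31.0%, a partner yield of 0.395, with 0.474 M of self-condensation product, 8.09% of left-handed substrate and 12.6% of right-handed substrate.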